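**Numbering used throughout.** Upper half: guaiane numbering C1–C15 (C1–C5 five-membered ring, C1/C5–C10 seven-membered ring, lactone C7–C11–C12–O–C8, C13 exocyclic methylene). Lower half: primed numbers, C10' tertiary carbinol (methyl C14'), C5'=C6', C7', C8', C9', lactone C11'–C13', side chain C4' (stereocentre, methyl C15')–C3'–C2'–C1'(O).

## The problem

The target joins two C15 units through a norbornene: bridgeheads C1 and C3, bridges C2 (acetoxy), C4=C5 and C13'–C11', with C1 also a member of the cycloheptane and C11' also the spiro carbon of the lower cis-fused lactone. The upper half is a hydroazulene with a trans-fused α-methylene lactone at C7/C8; the lower half is a cyclohexene with a cis-fused lactone at C7'/C8', a tertiary allylic alcohol at C10' and an acyclic stereocentre C4' on the ring alkene. Eleven stereocentres must be set (C1, C2, C3, C7, C8, C10; C4', C7', C8', C10', C11'). C7/C8 and C7'/C8'/C10' lie in different halves and cannot control one another, so each half has to be made enantiopure; C4' has no cyclic neighbour and needs reagent control. Within the core a relay is available: the C8 oxygen can bias C10, the C10 methyl can direct C1, C1 fixes C3 by ring constraint, the convex face of the lower lactone fixes C11', and the norbornenone shape fixes C2. Fragile groups are the two α-methylene lactones (Michael acceptors, prone to base-induced alkene migration), the acid-labile tertiary allylic alcohol, the two acetates beside a free tertiary hydroxyl, and the strained tetrasubstituted C4=C5 alkene. The enabling feature is that quaternary C1 lies between C10 (CH–CH3) and C13' (CH2 leading to C11'): C10–CH3 and C1–C13' are an anti vicinal pair across a former C1=C10 enone of a C2 ketone, and C13' is the β-carbon of the lower methylene lactone. Only one Michael acceptor may be present during the union, so the upper lactone must be masked.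

## Retrosynthesis

**Acetates and upper lactone (57 ⇐ 56 ⇐ 54).** The two acetates are removed first, then the C12–O8 lactone bond, giving pentaol 54. The upper lactone is carried as a 2-methylene-1,4-diol because a second α-methylene lactone would compete in every enolate step. The forward steps must oxidise one allylic primary alcohol in the presence of four other hydroxyls and then acetylate a primary and a secondary hydroxyl beside a tertiary one.

**C2–H and C3–C11' (54 ⇐ 53 ⇐ 52 ⇐ 50).** Desilylation and hydride addition lead back to norbornenone 52, and cutting C3–C11' opens the bicycle to diketo-type adduct 50. This bond is chosen over C1–C13' for the ring closure because C3 is the only enolisable position of the ketone in 50 (C1 is quaternary) and is doubly activated by C2=O and C4=C5. An oxidative coupling of the ketone dienolate and the lactone enolate forms the 1,4-dicarbonyl directly. The closure must select the convex face of the lactone enolate.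

**C10–CH3 and C1–C13' (50 ⇐ 24 + 46 + 47).** Both bonds are cut together. This divides the molecule into two halves of similar size, upper dienone 24 and lower methylene lactone 46, plus the cuprate 47. The neighbouring option of joining the halves at C3–C11' first would leave the quaternary centre C1 to be made inside a crowded ring. The forward step must give the trans C10/C1 pair and α-attack at C1.

**Upper half, rings (24 ⇐ 23 ⇐ 22 ⇐ 20 ⇐ 17 ⇐ 16 ⇐ 15 ⇐ 13 + 4).** The base-sensitive C2 ketone is made last, by neutral oxidation of dienol 23. The silylated diol 22 comes from lactone 20 by reduction, and 20 from tricycle 17 by methylenation. The C1=C10 bond of 17 is cut by ring-closing metathesis to diene 16, which keeps C4=C5 fixed in place from the start. The C5–C6 bond is cut by Negishi coupling into iodomethyl lactone 13 and iodoenone 4. Methylenation must follow ring closure, because an α-methylene group would offer a competing five-membered metathesis.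

**Upper half, stereocentres (13 ⇐ 12 ⇐ 11 ⇐ 10 ⇐ 9 ⇐ 7 ⇐ 5 + 6; 4 ⇐ 3 ⇐ 1).** The trans C7/C8 pair of 13 comes from lactone aldehyde 11, which traces back through homoallylic alcohol 10, cyclopropane carbaldehyde 9 and cyclopropane 7 to methyl furan-2-carboxylate 5 and ethyl diazoacetate 6. One catalytic asymmetric step sets the absolute configuration, and the allyl group supplies C9/C10. Iodoenone 4 comes in two steps from 3-methylcyclopentenone 1; its oxygenated carbon becomes C2.

**Lower half, lactone and side chain (46 ⇐ 45 ⇐ 35 + 41).** The lactone carbonyl is removed to cyclic allylic ether 45, which survives organolithium chemistry. The C5'–C4' bond is cut by a Zweifel olefination between the alkenyllithium from hydrazone 35 and secondary boronic ester 41. This transfers the C4' configuration stereospecifically, which a B-alkyl Suzuki coupling of a secondary borane could not guarantee.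

**Lower half, ring (35 ⇐ 34 ⇐ 33 ⇐ 32 ⇐ 31 ⇐ 30 ⇐ 29 ⇐ 27 ⇐ 26 ⇐ 25; 41 ⇐ 37 + 38, 37 ⇐ 36).** The C8'–O bond is cut by iodoetherification, which delivers oxygen from the C7' substituent and so gives the cis fusion. The tertiary alcohol and the C8'=C9' alkene of 29 come from the hydroxyl-directed epoxide 27 of cis-carveol 26, and hence from (S)-carvone 25, whose C5 becomes C7'. Boronate 41 comes from the silyl ether of allyl alcohol 36 and ethyl 2,4,6-triisopropylbenzoate 38.

## Roads not taken

**Alternative 1: transannular vinyl radical closure.** The cut is C1–C5. The precursor is ten-membered vinyl bromide A1, which already contains the C1–C2–C3–C11'–C13' ring and the whole lower half. With Bu3SnH the C5 vinyl radical adds across the ring to C1 of the tetrasubstituted C1=C10 alkene, and the C10 radical is reduced to give A2.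
- Merits: one step closes the cyclopentene and the cycloheptane, C4=C5 is delivered directly, and no strong base touches the assembled dimer.
- Weak points: C3–C11' and C1–C13' must be made before the key step. A1 needs a ten-membered ring with a tetrasubstituted alkene of defined geometry. Attack at a fully substituted alkene carbon competes with 1,5-hydrogen abstraction and direct reduction of the vinyl radical. C10 is set by hydrogen transfer from the stannane without an evident controlling element. A2 still lacks the exocyclic methylene.
- Comparison: this road is better in ring-forming economy (two rings at once) and avoids enolate chemistry on the dimer. The chosen plan sets against it a bimolecular union of two separately made halves and a C10/C1 relationship fixed by the trans course of addition and trapping.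

**Alternative 2: pinacol closure, then deoxygenation.** The cut is C4–C5. The precursor is spiro diketone A3. SmI2 (samarium diiodide, divalent samarium) couples the C4 methyl ketone with the C5 cycloheptanone carbonyl to give cis-diol A4, which must then be deoxygenated to the C4=C5 alkene (for example by a Corey–Winter sequence).
- Merits: ketyl–ketone closures of five-membered rings are dependable, the cis diol is predictable, the conditions are neutral, and C2 is already at the alcohol level.
- Weak points: A3 already holds quaternary C1, C3 and spiro C11', so the hardest bonds precede the key step. Both ketyls carry a β-silyloxy group (C2) that can be expelled. A ditertiary diol on a norbornane must be turned into a strained tetrasubstituted alkene, which costs at least two further steps on a hindered substrate.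
- Comparison: the ring closure itself is more reliable than an oxidative enolate coupling. The chosen plan sets against it that C4=C5 is present from the upper-half fragment onward and no deoxygenation is needed.

**Alternative 3: ketyl–enone cyclisation.** The cut is C2–C3. The precursor is aldehyde A5, a spiro cyclohexenone with the C2 formyl group on quaternary C1. SmI2 (samarium diiodide, divalent samarium) forms the ketyl, which adds to C3, the β-carbon of the enone, giving 7-hydroxynorbornanone A6.
- Merits: 5-exo ketyl additions to enones are well precedented, the C2 carbinol configuration is set in the ring-forming step, and no strong base is used.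
- Weak points: A6 has neither the cycloheptane, nor C4=C5, nor the upper lactone. C6, C7 and C11–C13 must be added and the C5 ketone converted into the alkene on a congested core. The neopentyl aldehyde and the spiro centre of A5 must be built beforehand.
- Comparison: this road is better for C2, which it sets directly where the chosen plan relies on a later hydride reduction. The chosen plan sets against it that the complete upper half (24) arrives as one piece, so that after the union only one ring closure and functional-group changes remain.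

Key step: step 30

Assumptions: in step 3 the (R,R) ligand is taken to give the mirror image of the cyclopropane known for the (S,S) ligand; compounds 3, 4 and 15–23 are carried as both epimers at the silyloxy carbon (later C2), which converge in 24.

## Route

Step 1
Reactants: 1 3-methylcyclopent-2-en-1-one
Product: 3 rac-3-methyl-5-(triethylsilyloxy)cyclopent-2-en-1-one, via silyl dienol ether 2 (not isolated)
Conditions: LiN(iPr)2, THF, −78 °C; Et3SiCl; then mCPBA, NaHCO3, CH2Cl2, −20 °C
Reagents that add atoms: chlorotriethylsilane, CC[Si](Cl)(CC)CC; 3-chloroperbenzoic acid, OOC(=O)c1cccc(Cl)c1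
Why: Kinetic α'-deprotonation and O-silylation give the cross-conjugated silyl dienol ether, whose enol double bond is epoxidised selectively; 1,4-silyl migration then gives the α'-silyloxy enone (Rubottom oxidation). The new centre is racemic and is erased in step 16.

Step 2
Reactants: 3 rac-3-methyl-5-(triethylsilyloxy)cyclopent-2-en-1-one
Product: 4 rac-2-iodo-3-methyl-5-(triethylsilyloxy)cyclopent-2-en-1-one
Conditions: I2, pyridine, CH2Cl2, 0 °C → rt
Reagents that add atoms: iodine, [I][I]
Why: α-Iodination of a cyclic enone by the iodine–pyridine addition–elimination sequence, a standard route to 2-iodocycloalkenones.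

Step 3
Reactants: 5 methyl furan-2-carboxylate; 6 ethyl diazoacetate
Product: 7 (1R,5R,6R)-cyclopropanated furan diester
Conditions: Cu(OTf)2 (1 mol%), 2,2'-(propane-2,2-diyl)bis[(4R)-4-isopropyl-4,5-dihydrooxazole] (1.2 mol%), PhNHNH2 (cat.), CH2Cl2, 0 °C, slow addition of 6
Reagents that add atoms: none
Why: Asymmetric cyclopropanation of the less substituted 4,5-double bond of the furan by a copper carbenoid (the divalent copper salt is reduced in situ to monovalent copper); the ester ends up exo and the bis(oxazoline) ligand sets the absolute configuration. Enantiomeric purity should be raised by crystallisation.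

Step 4
Reactants: 7 (1R,5R,6R)-cyclopropanated furan diester
Product: 9 (1R,2R,3R)-cyclopropane carbaldehyde oxalate, via ozonide 8 (not isolated)
Conditions: O3, CH2Cl2, −78 °C; then Me2S, −78 °C → rt
Reagents that add atoms: ozone, [O-][O+]=O
Why: Ozonolysis of the enol ether double bond turns the ring CH into the formyl group and the ester-bearing carbon into the oxalate; the three cyclopropane centres are untouched.

Step 5
Reactants: 9 (1R,2R,3R)-cyclopropane carbaldehyde oxalate
Product: 10 homoallylic alcohol
Conditions: allylSiMe3, BF3·OEt2, CH2Cl2, −78 °C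
Reagents that add atoms: allyltrimethylsilane, C=CC[Si](C)(C)C
Why: Hosomi–Sakurai allylation; Felkin–Anh addition to the cyclopropyl aldehyde should set the carbinol centre (later C8) and brings in C9/C10 as the allyl group.

Step 6
Reactants: 10 homoallylic alcohol
Product: 11 (2R,3S)-2-allyl-5-oxotetrahydrofuran-3-carbaldehyde
Conditions: Ba(OH)2·8H2O, MeOH, 0 °C
Reagents that add atoms: none
Why: Oxalate cleavage unmasks a donor–acceptor cyclopropanol that opens by retro-aldol reaction, and the γ-hydroxy ester lactonises; the trans lactone (C7/C8) is also the thermodynamic one because the centre α to the aldehyde can equilibrate.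

Step 7
Reactants: 11 (2R,3S)-2-allyl-5-oxotetrahydrofuran-3-carbaldehyde
Product: 12 (4R,5R)-5-allyl-4-(hydroxymethyl)dihydrofuran-2(3H)-one
Conditions: NaBH4, MeOH, −20 °C; AcOH quench
Reagents that add atoms: none
Why: Chemoselective aldehyde reduction; low temperature and an acidic quench should prevent translactonisation to the primary alkoxide.

Step 8
Reactants: 12 (4R,5R)-5-allyl-4-(hydroxymethyl)dihydrofuran-2(3H)-one
Product: 13 (4S,5R)-5-allyl-4-(iodomethyl)dihydrofuran-2(3H)-one
Conditions: I2, PPh3, imidazole, CH2Cl2, 0 °C
Reagents that add atoms: iodine, [I][I]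
Why: Appel iodination of the primary alcohol; no stereocentre is involved.

Step 9
Reactants: 13 (4S,5R)-5-allyl-4-(iodomethyl)dihydrofuran-2(3H)-one; 4 rac-2-iodo-3-methyl-5-(triethylsilyloxy)cyclopent-2-en-1-one
Product: 15 coupled enone lactone, via alkylzinc iodide 14 (not isolated)
Conditions: Zn, LiCl, THF, 35 °C; then 4, Pd(OAc)2 (3 mol%), SPhos (6 mol%), THF, rt
Reagents that add atoms: none
Why: LiCl-assisted zinc insertion gives a primary alkylzinc that tolerates the lactone; Negishi coupling with the α-iodoenone (zerovalent palladium formed in situ) makes the C5–C6 bond without touching C7 or C8.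

Step 10
Reactants: 15 coupled enone lactone
Product: 16 exocyclic diene lactone
Conditions: Zn, CH2Br2, TiCl4, THF/CH2Cl2, 0 °C → rt
Reagents that add atoms: dibromomethane, BrCBr
Why: Takai–Lombardo methylenation is non-basic and selective for the ketone over the lactone; the enone becomes the 1,3-diene whose methylene carbon is needed for ring closure.

Step 11
Reactants: 16 exocyclic diene lactone
Product: 17 tricyclic diene lactone
Conditions: second-generation Grubbs catalyst RuCl2(=CHPh)(PCy3)(H2IMes) (5 mol%), PhMe, 80 °C, high dilution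
Reagents that add atoms: none
Why: Ring-closing metathesis between the allyl alkene and the methylene terminus of the diene forms C1=C10 and the seven-membered ring; the tetrasubstituted C4=C5 alkene is inert, and the lactone α-carbon is still saturated so no five-membered closure competes.

Step 12
Reactants: 17 tricyclic diene lactone
Product: 20 tricyclic α-methylene lactone, via Mannich base 18 (not isolated), via trimethylammonium iodide 19 (not isolated)
Conditions: LiN(iPr)2, THF, −78 °C; CH2=NMe2+ I−; then MeI, MeOH, rt; then NaHCO3 (aq), CH2Cl2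
Reagents that add atoms: N,N-dimethylmethyleneiminium iodide (Eschenmoser's salt), C=[N+](C)C.[I-]
Why: The lactone enolate is the only accessible carbanion; aminomethylation, quaternisation and elimination is the standard α-methylenation of butanolides.

Step 13
Reactants: 20 tricyclic α-methylene lactone
Product: 21 2-methylene-1,4-diol
Conditions: iBu2AlH (4 equiv), CH2Cl2, −78 → 0 °C; then KNaC4H4O6 (aq)
Reagents that add atoms: none
Why: 1,2-Reduction of the α-methylene lactone gives the C8/C12 diol and removes the upper Michael acceptor for the coupling steps.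

Step 14
Reactants: 21 2-methylene-1,4-diol
Product: 22 bis(tert-butyldimethylsilyl) ether
Conditions: tBuMe2SiCl, imidazole, DMAP (cat.), DMF, 40 °C
Reagents that add atoms: tert-butylchlorodimethylsilane, CC(C)(C)[Si](C)(C)Cl
Why: Standard silylation of a primary allylic and a secondary alcohol; neutral conditions spare the dienyl silyl ether.

Step 15
Reactants: 22 bis(tert-butyldimethylsilyl) ether
Product: 23 dienol
Conditions: HF·pyridine, pyridine, THF, 0 °C
Reagents that add atoms: none
Why: Buffered fluoride cleaves the secondary triethylsilyl ether in preference to the tert-butyldimethylsilyl ethers and avoids ionisation of the dienyl carbinol.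

Step 16
Reactants: 23 dienol
Product: 24 upper-half hydroazulene dienone
Conditions: MnO2 (activated, excess), CH2Cl2, rt
Reagents that add atoms: none
Why: Neutral allylic oxidation converges both C2 epimers; making the ketone last and without base keeps C4=C5 out of conjugation-driven migration.

Step 17
Reactants: 25 (S)-carvone
Product: 26 (1S,5S)-cis-carveol
Conditions: NaBH4, CeCl3·7H2O, MeOH, −78 → 0 °C
Reagents that add atoms: none
Why: Luche 1,2-reduction; axial hydride delivery gives the alcohol cis to the isopropenyl group.

Step 18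
Reactants: 26 (1S,5S)-cis-carveol
Product: 27 syn-epoxy alcohol
Conditions: VO(acac)2 (2 mol%), tBuOOH, PhMe, 0 °C → rt
Reagents that add atoms: tert-butyl hydroperoxide, CC(C)(C)OO
Why: Hydroxyl-directed epoxidation places the oxygen on the face of the hydroxyl and isopropenyl groups, which sets C10'; the isopropenyl alkene is not an allylic alcohol and stays intact.

Step 19
Reactants: 27 syn-epoxy alcohol
Product: 29 diene diol, via hydroxy selenide 28 (not isolated)
Conditions: (PhSe)2, NaBH4, EtOH, 78 °C; then H2O2 (30%), THF, 0 °C → rt
Reagents that add atoms: none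
Why: Selenolate opens the epoxide at the less hindered C9' (trans-diaxial); the selenoxide can eliminate only toward C8' because C10' bears no hydrogen, giving the tertiary allylic alcohol with C10' intact.

Step 20
Reactants: 29 diene diol
Product: 30 α-hydroxy ketone
Conditions: (COCl)2, DMSO, CH2Cl2, −78 °C; then Et3N
Reagents that add atoms: none
Why: Swern oxidation of the secondary alcohol only; the tertiary alcohol cannot react and no glycol cleavage occurs.

Step 21
Reactants: 30 α-hydroxy ketone
Product: 31 allylic alcohol
Conditions: SeO2 (0.3 equiv), tBuOOH (3 equiv), CH2Cl2, rt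
Reagents that add atoms: tert-butyl hydroperoxide, CC(C)(C)OO
Why: Ene reaction and [2,3]-shift hydroxylate the methyl group of the 1,1-disubstituted alkene; the ring alkene has only the shared methine as allylic hydrogen and should react more slowly.

Step 22
Reactants: 31 allylic alcohol
Product: 32 iodo ether
Conditions: I2, NaHCO3, MeCN, 0 °C
Reagents that add atoms: iodine, [I][I]
Why: 5-exo iodoetherification delivers oxygen to C8' from the C7' substituent, so the new ring is necessarily cis-fused (C8' set); with C5' already a ketone no bridged ether can form from that position.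

Step 23
Reactants: 32 iodo ether
Product: 33 ether ketone
Conditions: Bu3SnH, AIBN (cat.), PhH, 80 °C
Reagents that add atoms: none
Why: Radical deiodination leaves C9' as CH2; the ketone, tertiary alcohol and exocyclic alkene are inert to the stannyl radical chain.

Step 24
Reactants: 33 ether ketone
Product: 34 triethylsilyl ether
Conditions: Et3SiOTf, 2,6-lutidine, CH2Cl2, −78 → −20 °C
Reagents that add atoms: triethylsilyl trifluoromethanesulfonate, CC[Si](CC)(CC)OS(=O)(=O)C(F)(F)F
Why: Silyl triflate silylates the hindered tertiary α-hydroxyl; the amine base is too weak to enolise the ketone at low temperature.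

Step 25
Reactants: 34 triethylsilyl ether
Product: 35 trisylhydrazone
Conditions: 2,4,6-iPr3C6H2SO2NHNH2, THF, rt
Reagents that add atoms: 2,4,6-triisopropylbenzenesulfonyl hydrazide, CC(C)c1cc(C(C)C)c(S(=O)(=O)NN)c(C(C)C)c1
Why: Condensation of the ketone with the arenesulfonyl hydrazide gives the Shapiro precursor.

Step 26
Reactants: 36 allyloxy(tert-butyl)dimethylsilane
Product: 37 3-(tert-butyldimethylsilyloxy)propyl pinacol boronate
Conditions: pinacolborane, [Ir(cod)Cl]2 (1.5 mol%), dppe (3 mol%), CH2Cl2, rt
Reagents that add atoms: pinacolborane, B1OC(C)(C)C(C)(C)O1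
Why: Iridium-catalysed hydroboration of a terminal alkene gives the linear boronic ester.

Step 27
Reactants: 38 ethyl 2,4,6-triisopropylbenzoate; 37 3-(tert-butyldimethylsilyloxy)propyl pinacol boronate
Product: 41 (R)-secondary boronic ester, via lithiated benzoate 39 (not isolated), via boronate complex 40 (not isolated)
Conditions: sBuLi, (−)-sparteine, Et2O, −78 °C; then 37; then MgBr2·OEt2, 35 °C
Reagents that add atoms: none
Why: Sparteine-mediated asymmetric deprotonation gives the (S)-lithiated benzoate; borylation with retention and 1,2-migration with inversion should give the (R)-boronic ester (lithiation–borylation). This sets C4' by reagent control.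

Step 28
Reactants: 35 trisylhydrazone; 41 (R)-secondary boronic ester
Product: 45 side-chain-bearing cyclic ether, via alkenyllithium 42 (not isolated), via boronate complex 43 (not isolated), via β-iodo boronic ester 44 (not isolated)
Conditions: nBuLi (2.1 equiv), THF, −78 → 0 °C; then 41, −78 °C; then I2, MeOH/THF, −78 °C; then NaOMe, −78 °C → rt
Reagents that add atoms: none
Why: The Shapiro reaction can only give the C5'=C6' alkenyllithium because C10' is quaternary; the derived boronate complex undergoes iodine-induced 1,2-migration with retention at C4', and deboronative elimination restores the alkene (Zweifel olefination).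

Step 29
Reactants: 45 side-chain-bearing cyclic ether
Product: 46 lower-half methylene lactone
Conditions: CrO3, 3,5-dimethylpyrazole, CH2Cl2, −20 °C
Reagents that add atoms: chromium trioxide, O=[Cr](=O)=O
Why: Allylic oxidation of the CH2 activated by both the ether oxygen and the exocyclic alkene turns the 3-methylenetetrahydrofuran into the α-methylene lactone; the ring alkene has no allylic CH2 or CH3.

Step 30
Reactants: 24 upper-half hydroazulene dienone; 46 lower-half methylene lactone; 47 lithium dimethylcuprate
Product: 50 Michael adduct joining both halves, via lithium dienolate 48 (not isolated), via lithium lactone enolate 49 (not isolated)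
Conditions: 47 (1.05 equiv, from CuI and 2 MeLi), Et2O, −78 °C; then 46, THF, −78 → −40 °C; then NH4Cl (aq)
Reagents that add atoms: lithium dimethylcuprate (47), [Li+].C[Cu-]C
Why: Me2CuLi (monovalent copper) transfers methyl to C10, the β-carbon of the C2 enone; 1,6-addition is closed because C4=C5 is only cross-conjugated. The lithium dienolate 48 (O–C2=C1–C5=C4) then adds through its α-carbon C1 to the unhindered exocyclic methylene of 46, and lactone enolate 49 is protonated on work-up. The closest known reaction types are the three-component coupling of an enone, an organocuprate and a Michael acceptor, and the α-alkylation of extended dienolates. No ring is closed. C10 is set by cuprate attack on the face of the cycloheptadienone anti to the C8 silyloxy group, and C1 by approach of the acceptor anti to the new vicinal methyl (trans course of addition and trapping); C11' is formed as a centre of no consequence. The step needs α (C1) rather than γ (C4) attack, which lithium dienolates favour at low temperature, and Michael addition rather than proton transfer from C3 of 24 or C7' of 46, which the non-basic cuprate, low temperature and reactive acceptor should secure. Silylation of the C8/C12 diol leaves 46 as the only acceptor, and the product ketone can enolise only toward C3.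

Step 31
Reactants: 50 Michael adduct joining both halves
Product: 52 norbornenone, via dilithium bis-enolate 51 (not isolated)
Conditions: LiN(iPr)2 (2.5 equiv), THF, −78 °C; then Fe(acac)3 (2.2 equiv), −78 → 0 °C
Reagents that add atoms: none
Why: Intramolecular oxidative enolate heterocoupling: one-electron oxidation by trivalent iron joins C3 of the ketone dienolate to C11' of the lactone enolate, closing the five-membered ring C1–C2–C3–C11'–C13' (coupling at C5 would give a four-membered ring). C3 is fixed by the bicycle, and C11' by attack on the convex face of the cis-fused lactone enolate, which places C7' exo and the lactone carbonyl endo.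

Step 32
Reactants: 52 norbornenone
Product: 53 C2 alcohol
Conditions: NaBH4, MeOH/THF, −20 °C
Reagents that add atoms: none
Why: The strained bridging ketone is reduced without touching the lactone; hydride should enter from the alkene face, since the face of the C13'–C11' bridge is blocked by exo C7', giving the alcohol syn to that bridge as 7-norbornenones normally do.

Step 33
Reactants: 53 C2 alcohol
Product: 54 pentaol
Conditions: Bu4NF, AcOH, THF, rt → 40 °C
Reagents that add atoms: none
Why: Buffered fluoride removes all four silyl groups without base-induced isomerisation of the methylene lactone or acid-induced ionisation of the tertiary allylic alcohol.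

Step 34
Reactants: 54 pentaol
Product: 56 triol bis-lactone, via lactol 55 (not isolated)
Conditions: MnO2 (activated, excess), CH2Cl2, rt
Reagents that add atoms: none
Why: Only the C12 hydroxyl is allylic and oxidisable; the enal is captured by the C8 hydroxyl and the lactol is oxidised on to the upper α-methylene lactone, while the C2, C1' and C10' hydroxyls are not allylic secondary or primary alcohols and remain.

Step 35
Reactants: 56 triol bis-lactone
Product: 57 CNP0257312.1
Conditions: Ac2O, pyridine, DMAP (cat.), CH2Cl2, 0 °C → rt
Reagents that add atoms: acetic anhydride, CC(=O)OC(C)=O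
Why: The primary C1' and secondary C2 hydroxyls are acetylated; the hindered tertiary C10' hydroxyl should not react under these conditions.

## Compound list

1 | 3-methylcyclopent-2-en-1-one | CC1=CC(=O)CC1 | starting material
2 | triethyl[(3-methylcyclopenta-1,3-dien-1-yl)oxy]silane | CC[Si](CC)(CC)OC1=CCC(C)=C1 | intermediate
3 | rac-3-methyl-5-(triethylsilyloxy)cyclopent-2-en-1-one | CC1=CC(=O)C(O[Si](CC)(CC)CC)C1 | intermediate
4 | rac-2-iodo-3-methyl-5-(triethylsilyloxy)cyclopent-2-en-1-one | CC1=C(I)C(=O)C(O[Si](CC)(CC)CC)C1 | intermediate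
5 | methyl furan-2-carboxylate | COC(=O)c1ccco1 | starting material
6 | ethyl diazoacetate | CCOC(=O)C=[N+]=[N-] | starting material
7 | 6-ethyl 3-methyl (1R,5R,6R)-2-oxabicyclo[3.1.0]hex-3-ene-3,6-dicarboxylate | COC(=O)C1=C[C@@H]2[C@@H](C(=O)OCC)[C@@H]2O1 | intermediate
8 | secondary ozonide (1,2,4-trioxolane) across the enol ether double bond of 7, cyclopropane centres as in 7 | COC(=O)C12O[C@H]3[C@H](C(=O)OCC)[C@H]3C(OO1)O2 | intermediate
9 | ethyl (1R,2R,3R)-2-formyl-3-[(methoxyoxalyl)oxy]cyclopropane-1-carboxylate | O=C[C@@H]1[C@@H](C(=O)OCC)[C@@H]1OC(=O)C(=O)OC | intermediate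
10 | ethyl 2-[(1R)-1-hydroxybut-3-en-1-yl]-3-[(methoxyoxalyl)oxy]cyclopropane-1-carboxylate, ring centres as in 9 | O[C@H](CC=C)[C@@H]1[C@@H](C(=O)OCC)[C@@H]1OC(=O)C(=O)OC | intermediate
11 | (2R,3S)-2-allyl-5-oxotetrahydrofuran-3-carbaldehyde (trans) | O=C[C@@H](CC(=O)O1)[C@H]1CC=C | intermediate
12 | (4R,5R)-5-allyl-4-(hydroxymethyl)dihydrofuran-2(3H)-one (trans) | OC[C@@H](CC(=O)O1)[C@H]1CC=C | intermediate
13 | (4S,5R)-5-allyl-4-(iodomethyl)dihydrofuran-2(3H)-one (trans) | IC[C@@H](CC(=O)O1)[C@H]1CC=C | intermediate
14 | {[(2R,3S)-2-allyl-5-oxotetrahydrofuran-3-yl]methyl}zinc iodide | I[Zn]C[C@@H](CC(=O)O1)[C@H]1CC=C | intermediate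
15 | 2-{[(2R,3S)-2-allyl-5-oxotetrahydrofuran-3-yl]methyl}-3-methyl-5-(triethylsilyloxy)cyclopent-2-en-1-one, both epimers at the silyloxy carbon | CC1=C(C[C@@H](CC(=O)O2)[C@H]2CC=C)C(=O)C(O[Si](CC)(CC)CC)C1 | intermediate
16 | diene from 15 with the ketone oxygen replaced by CH2 (1-methyl-3-methylene-4-silyloxycyclopentene carrying the trans lactone side chain at C2), both silyloxy epimers | CC1=C(C[C@@H](CC(=O)O2)[C@H]2CC=C)C(=C)C(O[Si](CC)(CC)CC)C1 | intermediate
17 | tricyclic lactone, guaiane numbering: C1=C10 and C4=C5 diene, C2 triethylsilyloxy (both epimers), trans-fused C7/C8 butanolide with saturated C11 | CC1=C2C[C@H]3CC(=O)O[C@@H]3CC=C2C(O[Si](CC)(CC)CC)C1 | intermediate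
18 | 17 bearing a dimethylaminomethyl group at C11 | CC1=C2C[C@H]3C(CN(C)C)C(=O)O[C@@H]3CC=C2C(O[Si](CC)(CC)CC)C1 | intermediate
19 | trimethylammonium iodide of 18 | CC1=C2C[C@H]3C(C[N+](C)(C)C)C(=O)O[C@@H]3CC=C2C(O[Si](CC)(CC)CC)C1.[I-] | intermediate
20 | 17 with an exocyclic methylene (C13) at C11 | CC1=C2C[C@H]3C(=C)C(=O)O[C@@H]3CC=C2C(O[Si](CC)(CC)CC)C1 | intermediate
21 | bicyclic diene diol: C8 hydroxyl and C7 3-hydroxyprop-1-en-2-yl group trans, C2 triethylsilyloxy (both epimers) | CC1=C2C[C@@H](C(=C)CO)[C@H](O)CC=C2C(O[Si](CC)(CC)CC)C1 | intermediate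
22 | bis(tert-butyldimethylsilyl) ether of 21 at C8–O and C12–O | CC1=C2C[C@@H](C(=C)CO[Si](C)(C)C(C)(C)C)[C@H](O[Si](C)(C)C(C)(C)C)CC=C2C(O[Si](CC)(CC)CC)C1 | intermediate
23 | C2 alcohol from 22 (both epimers), diene C1=C10/C4=C5 | CC1=C2C[C@@H](C(=C)CO[Si](C)(C)C(C)(C)C)[C@H](O[Si](C)(C)C(C)(C)C)CC=C2C(O)C1 | intermediate
24 | upper-half dienone: C2 ketone, C1=C10 and C4=C5, C8 silyloxy trans to the C7 3-silyloxyprop-1-en-2-yl group | O=C1CC(C)=C2C[C@@H](C(=C)CO[Si](C)(C)C(C)(C)C)[C@H](O[Si](C)(C)C(C)(C)C)CC=C12 | intermediate
25 | (S)-carvone | CC1=CC[C@@H](CC1=O)C(C)=C | starting material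
26 | (1S,5S)-cis-carveol | C1C=C(C)[C@@H](O)C[C@H]1C(C)=C | intermediate
27 | 2,3-epoxide of 26 with the oxirane on the face of the hydroxyl and isopropenyl groups | C1[C@H]2O[C@@]2(C)[C@@H](O)C[C@H]1C(C)=C | intermediate
28 | 2-methyl-3-(phenylselanyl)-5-isopropenylcyclohexane-1,2-diol; both hydroxyls cis to isopropenyl, selenium trans to them | C1[C@H]([Se]c2ccccc2)[C@@](C)(O)[C@@H](O)C[C@H]1C(C)=C | intermediate
29 | 2-methyl-5-isopropenylcyclohex-3-ene-1,2-diol; both hydroxyls cis to isopropenyl | C1=C[C@@](C)(O)[C@@H](O)C[C@H]1C(C)=C | intermediate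
30 | 2-hydroxy-2-methyl-5-isopropenylcyclohex-3-en-1-one; hydroxyl cis to isopropenyl | C1=C[C@@](C)(O)C(=O)C[C@H]1C(C)=C | intermediate
31 | 2-hydroxy-5-(3-hydroxyprop-1-en-2-yl)-2-methylcyclohex-3-en-1-one; hydroxyl cis to the side chain | C1=C[C@@](C)(O)C(=O)C[C@H]1C(=C)CO | intermediate
32 | cis-fused 3-methylenehexahydrobenzofuran-5-one with C10' hydroxyl (cis to the ether oxygen) and C9' iodide (trans to the ether oxygen) | C=C1CO[C@H]2[C@H](I)[C@@](C)(O)C(=O)C[C@@H]12 | intermediate
33 | deiodinated ether ketone: cis-fused 3-methylene ether, C5' ketone, C10' hydroxyl cis to the C8' oxygen | C=C1CO[C@H]2C[C@@](C)(O)C(=O)C[C@@H]12 | intermediate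
34 | triethylsilyl ether of 33 at C10' | C=C1CO[C@H]2C[C@@](C)(O[Si](CC)(CC)CC)C(=O)C[C@@H]12 | intermediate
35 | 2,4,6-triisopropylbenzenesulfonylhydrazone of 34 | C=C1CO[C@H]2C[C@@](C)(O[Si](CC)(CC)CC)C(=NNS(=O)(=O)c3c(C(C)C)cc(C(C)C)cc3C(C)C)C[C@@H]12 | intermediate
36 | allyloxy(tert-butyl)dimethylsilane (commercial silyl ether of allyl alcohol) | C=CCO[Si](C)(C)C(C)(C)C | starting material
37 | tert-butyldimethyl[3-(4,4,5,5-tetramethyl-1,3,2-dioxaborolan-2-yl)propoxy]silane | CC(C)(C)[Si](C)(C)OCCCB1OC(C)(C)C(C)(C)O1 | intermediate
38 | ethyl 2,4,6-triisopropylbenzoate | CCOC(=O)c1c(C(C)C)cc(C(C)C)cc1C(C)C | starting material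
39 | (S)-1-lithioethyl 2,4,6-triisopropylbenzoate (sparteine complex) | [Li][C@@H](C)OC(=O)c1c(C(C)C)cc(C(C)C)cc1C(C)C | intermediate
40 | lithium boronate complex of 39 and 37 | [Li+].C[C@@H](OC(=O)c1c(C(C)C)cc(C(C)C)cc1C(C)C)[B-]2(CCCO[Si](C)(C)C(C)(C)C)OC(C)(C)C(C)(C)O2 | intermediate
41 | (R)-tert-butyldimethyl{[4-(4,4,5,5-tetramethyl-1,3,2-dioxaborolan-2-yl)pentyl]oxy}silane | C[C@H](CCCO[Si](C)(C)C(C)(C)C)B1OC(C)(C)C(C)(C)O1 | intermediate
42 | C5' alkenyllithium (C5'=C6') from 35 | C=C1CO[C@H]2C[C@@](C)(O[Si](CC)(CC)CC)C([Li])=C[C@@H]12 | intermediate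
43 | lithium alkenyl(sec-alkyl) pinacol boronate complex of 42 and 41 | C=C1CO[C@H]2C[C@@](C)(O[Si](CC)(CC)CC)C([B-]3(OC(C)(C)C(C)(C)O3)[C@H](C)CCCO[Si](C)(C)C(C)(C)C)=C[C@@H]12.[Li+] | intermediate
44 | β-iodo boronic ester: C5' bears the boronate and the (R)-side chain, C6' bears iodine | C=C1CO[C@H]2C[C@@](C)(O[Si](CC)(CC)CC)C(B3OC(C)(C)C(C)(C)O3)([C@H](C)CCCO[Si](C)(C)C(C)(C)C)C(I)[C@@H]12 | intermediate
45 | cyclic ether: cis-fused 3-methylenetetrahydrofuran on the C5'=C6' cyclohexene, C10' triethylsilyloxy cis to the C8' oxygen, (R)-C4' side chain with terminal silyloxy group | C=C1CO[C@H]2C[C@@](C)(O[Si](CC)(CC)CC)C([C@H](C)CCCO[Si](C)(C)C(C)(C)C)=C[C@@H]12 | intermediate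
46 | lower-half methylene lactone (45 with C12' as lactone carbonyl) | C=C1C(=O)O[C@H]2C[C@@](C)(O[Si](CC)(CC)CC)C([C@H](C)CCCO[Si](C)(C)C(C)(C)C)=C[C@H]21 | intermediate
47 | lithium dimethylcuprate | [Li+].C[Cu-]C | starting material
48 | lithium dienolate (O–C2=C1, C4=C5) with the C10 methyl anti to the C8 silyloxy group | [Li]OC1=C2[C@H](C)C[C@@H](O[Si](C)(C)C(C)(C)C)[C@H](C(=C)CO[Si](C)(C)C(C)(C)C)CC2=C(C)C1 | intermediate
49 | lithium enolate of the lower lactone in the Michael adduct | CC(C)(C)[Si](C)(C)O[C@@H]2C[C@@H](C)[C@@]3(CC5=C(O[Li])O[C@H]6C[C@@](C)(O[Si](CC)(CC)CC)C([C@H](C)CCCO[Si](C)(C)C(C)(C)C)=C[C@H]65)C(=O)CC(C)=C3C[C@H]2C(=C)CO[Si](C)(C)C(C)(C)C | intermediate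
50 | Michael adduct: C1 quaternary (C13' anti to the C10 methyl), C2 ketone, C3H2, C4=C5; C11' drawn as the epimer from convex-face protonation | CC(C)(C)[Si](C)(C)O[C@@H]2C[C@@H](C)[C@@]3(C[C@H]5C(=O)O[C@H]6C[C@@](C)(O[Si](CC)(CC)CC)C([C@H](C)CCCO[Si](C)(C)C(C)(C)C)=C[C@H]65)C(=O)CC(C)=C3C[C@H]2C(=C)CO[Si](C)(C)C(C)(C)C | intermediate
51 | dilithium bis-enolate (C2–O/C3 dienolate and C12'–O/C11' lactone enolate) | CC(C)(C)[Si](C)(C)O[C@@H]2C[C@@H](C)[C@@]3(CC5=C(O[Li])O[C@H]6C[C@@](C)(O[Si](CC)(CC)CC)C([C@H](C)CCCO[Si](C)(C)C(C)(C)C)=C[C@H]65)C(O[Li])=CC(C)=C3C[C@H]2C(=C)CO[Si](C)(C)C(C)(C)C | intermediate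
52 | norbornenone: C3–C11' bond formed, C2 ketone on the one-carbon bridge, C7' exo and lactone carbonyl endo | CC(C)(C)[Si](C)(C)O[C@@H]2C[C@@H](C)[C@]34C[C@]5(C(=O)O[C@H]6C[C@@](C)(O[Si](CC)(CC)CC)C([C@H](C)CCCO[Si](C)(C)C(C)(C)C)=C[C@H]65)[C@H](C(C)=C3C[C@H]2C(=C)CO[Si](C)(C)C(C)(C)C)C4=O | intermediate
53 | C2 alcohol, hydroxyl syn to the C13'–C11' bridge | CC(C)(C)[Si](C)(C)O[C@@H]2C[C@@H](C)[C@]34C[C@]5(C(=O)O[C@H]6C[C@@](C)(O[Si](CC)(CC)CC)C([C@H](C)CCCO[Si](C)(C)C(C)(C)C)=C[C@H]65)[C@H](C(C)=C3C[C@H]2C(=C)CO[Si](C)(C)C(C)(C)C)[C@H]4O | intermediate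
54 | pentaol (C2, C8, C12, C10', C1' hydroxyls) | O[C@@H]2C[C@@H](C)[C@]34C[C@]5(C(=O)O[C@H]6C[C@@](C)(O)C([C@H](C)CCCO)=C[C@H]65)[C@H](C(C)=C3C[C@H]2C(=C)CO)[C@H]4O | intermediate
55 | upper lactol (C12 hemiacetal, trans-fused at C7/C8) | C=C1C(O)O[C@@H]2C[C@@H](C)[C@]34C[C@]5(C(=O)O[C@H]6C[C@@](C)(O)C([C@H](C)CCCO)=C[C@H]65)[C@H](C(C)=C3C[C@@H]12)[C@H]4O | intermediate
56 | triol bis-lactone (target without the two acetyl groups) | C=C1C(=O)O[C@@H]2C[C@@H](C)[C@]34C[C@]5(C(=O)O[C@H]6C[C@@](C)(O)C([C@H](C)CCCO)=C[C@H]65)[C@H](C(C)=C3C[C@@H]12)[C@H]4O | intermediate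
57 | CNP0257312.1 | C=C1C(=O)O[C@@H]2C[C@@H](C)[C@]34C[C@]5(C(=O)O[C@H]6C[C@@](C)(O)C([C@H](C)CCCOC(C)=O)=C[C@H]65)[C@H](C(C)=C3C[C@@H]12)[C@H]4OC(C)=O | target

## Step count and risks

Total: 35 steps. Longest linear sequence: 20 steps (steps 3–16, then 30–35). The lower half takes 11 linear steps (17–25, 28, 29), with branches of 2 steps each for 4 (steps 1–2) and 41 (steps 26–27).

**Step 30 (key step).** The most likely failure is proton transfer instead of C–C bond formation: enolate 48 is quenched by the doubly allylic C7'–H of 46 or by C3–H of unreacted 24. Poor facial selectivity at C10 and γ-attack at C4 are the other risks. Fallback: from 24, the cuprate addition is quenched with NH4Cl and the methylated β,γ-unsaturated ketone F1 is isolated, so that the C10 configuration can be secured by separation. F1 is then added to 46 as its thermodynamic dienolate under catalytic KOtBu in tBuOH/THF at 0 °C, a classical base-catalysed Michael addition, which returns to the route at 50.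

**Step 31.** Incomplete double enolisation, intermolecular coupling or attack on the concave lactone face would lower the yield of the bicycle. Fallback: from 50, the bis-enolate is trapped with Me3SiCl to give the isolated bis(trimethylsilyl) dienol ether–ketene acetal F2. This is oxidised with (NH4)2Ce(NO3)6 (tetravalent cerium) and NaHCO3 in MeCN at −10 °C, the known oxidative coupling of silyl bis-enol ethers, and returns at 52.

**Step 28.** Ate-complex formation next to the quaternary silyloxy carbon may be slow, and in a ring the boron and iodine of 44 end up cis, so the elimination cannot be antiperiplanar; protodeboronation or an alkenyl iodide could result. Fallback: from 34, KN(SiMe3)2 and PhNTf2 give enol triflate F3. Negishi coupling with the racemic secondary alkylzinc bromide F4 (Pd(OAc)2, CPhos) gives 45 together with its C4' epimer F5; these are diastereomers and are separated by chromatography. The route is rejoined at 45.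

**Step 29.** Competing hydrogen abstraction at the doubly allylic C7'–H, or low conversion of the hindered ether, is the likely failure. Fallback: from 45, reductive cleavage of the allylic C12'–O bond with Li and 4,4'-di-tert-butylbiphenyl in THF at −78 °C gives hydroxy isopropenyl compound F6. SeO2/tBuOOH hydroxylates the isopropenyl methyl to diol F7, and MnO2 closes the lactone, returning at 46.

**Step 11.** Slow engagement of the hindered diene terminus could let oligomerisation through the allyl group take over. Fallback: from 15, ring-closing carbonyl–olefin metathesis with stoichiometric Mo(=CHCMe2Ph)(=N-2,6-iPr2C6H3)[OCMe(CF3)2]2: alkylidene exchange at the terminal alkene followed by Wittig-like closure on the ring ketone. This gives 17 directly and bypasses 16.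

## Further compounds

F1 | step 30 | 10-methyl β,γ-unsaturated ketone (C2 ketone, C1–H, C4=C5; C10 methyl anti to the C8 silyloxy group) | O=C1CC(C)=C2C[C@@H](C(=C)CO[Si](C)(C)C(C)(C)C)[C@H](O[Si](C)(C)C(C)(C)C)C[C@@H](C)C12
F2 | step 31 | bis(trimethylsilyl) dienol ether–ketene acetal of 50 | CC(C)(C)[Si](C)(C)O[C@@H]2C[C@@H](C)[C@@]3(CC5=C(O[Si](C)(C)C)O[C@H]6C[C@@](C)(O[Si](CC)(CC)CC)C([C@H](C)CCCO[Si](C)(C)C(C)(C)C)=C[C@H]65)C(O[Si](C)(C)C)=CC(C)=C3C[C@H]2C(=C)CO[Si](C)(C)C(C)(C)C
F3 | step 28 | C5' enol triflate of 34 | C=C1CO[C@H]2C[C@@](C)(O[Si](CC)(CC)CC)C(OS(=O)(=O)C(F)(F)F)=C[C@@H]12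
F4 | step 28 | rac-[5-(tert-butyldimethylsilyloxy)pentan-2-yl]zinc bromide | Br[Zn]C(C)CCCO[Si](C)(C)C(C)(C)C
F5 | step 28 | C4' epimer of 45 | C=C1CO[C@H]2C[C@@](C)(O[Si](CC)(CC)CC)C([C@@H](C)CCCO[Si](C)(C)C(C)(C)C)=C[C@@H]12
F6 | step 29 | ring-opened C8' alcohol with C7' isopropenyl group | O[C@H]2C[C@@](C)(O[Si](CC)(CC)CC)C([C@H](C)CCCO[Si](C)(C)C(C)(C)C)=C[C@H]2C(C)=C
F7 | step 29 | lower-half 2-methylene-1,4-diol (C8' and C12' hydroxyls) | O[C@H]2C[C@@](C)(O[Si](CC)(CC)CC)C([C@H](C)CCCO[Si](C)(C)C(C)(C)C)=C[C@H]2C(=C)CO
F0 | step 11 | none | none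
A1 | alternative 1 | ten-membered-ring C5 vinyl bromide with C1=C10 alkene | C1C(=O)O[C@@H]2CC(C)=C4C[C@]5(C(=O)O[C@H]6C[C@@](C)(O[Si](CC)(CC)CC)C([C@H](C)CCCO[Si](C)(C)C(C)(C)C)=C[C@H]65)[C@H](C(C)=C(Br)C[C@@H]12)[C@H]4O[Si](C)(C)C(C)(C)C
A2 | alternative 1 | full carbon skeleton lacking the exocyclic methylene | C1C(=O)O[C@@H]2C[C@@H](C)[C@]34C[C@]5(C(=O)O[C@H]6C[C@@](C)(O[Si](CC)(CC)CC)C([C@H](C)CCCO[Si](C)(C)C(C)(C)C)=C[C@H]65)[C@H](C(C)=C3C[C@@H]12)[C@H]4O[Si](C)(C)C(C)(C)C
A3 | alternative 2 | spiro diketone (C4 methyl ketone on C3, C5 cycloheptanone) | CC(C)(C)[Si](C)(C)O[C@@H]2C[C@@H](C)[C@@]4(C(=O)C[C@H]2C(=C)CO[Si](C)(C)C(C)(C)C)C[C@]5(C(=O)O[C@H]6C[C@@](C)(O[Si](CC)(CC)CC)C([C@H](C)CCCO[Si](C)(C)C(C)(C)C)=C[C@H]65)[C@H](C(C)=O)[C@H]4O[Si](C)(C)C(C)(C)C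
A4 | alternative 2 | bridged cis-4,5-diol | CC(C)(C)[Si](C)(C)O[C@@H]2C[C@@H](C)[C@]34C[C@]5(C(=O)O[C@H]6C[C@@](C)(O[Si](CC)(CC)CC)C([C@H](C)CCCO[Si](C)(C)C(C)(C)C)=C[C@H]65)[C@H]([C@@](C)(O)[C@]3(O)C[C@H]2C(=C)CO[Si](C)(C)C(C)(C)C)[C@H]4O[Si](C)(C)C(C)(C)C
A5 | alternative 3 | C2 aldehyde on quaternary C1 of the spiro cyclohexenone | CC(C)(C)[Si](C)(C)OCC[C@@H](C)[C@]3(C=O)C[C@]5(C(=O)O[C@H]6C[C@@](C)(O[Si](CC)(CC)CC)C([C@H](C)CCCO[Si](C)(C)C(C)(C)C)=C[C@H]65)C=C(C)C3=O
A6 | alternative 3 | 7-hydroxybicyclo[2.2.1]heptan-2-one spiro lactone | CC(C)(C)[Si](C)(C)OCC[C@@H](C)[C@]34C[C@]5(C(=O)O[C@H]6C[C@@](C)(O[Si](CC)(CC)CC)C([C@H](C)CCCO[Si](C)(C)C(C)(C)C)=C[C@H]65)[C@H]([C@H](C)C3=O)[C@H]4O
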